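**Assumption:** one‑pot operations (borylation/oxidation, carboalumination/CH2O trapping, lithiation/cupration/alkylation) are counted as single steps, and hex‑5‑ynoic acid, resorcinol and catechol are taken as the commercial starting materials.

## Retrosynthetic overview

1. Ring C is closed last by intramolecular Mitsunobu etherification (O1–C2, inversion) of an (R)‑β‑hydroxy aryl ketone; rings A and B come from resorcinol and catechol.
2. Key late coupling: the C4–C4a bond, from a fully substituted aryllithium (ring A + C10 side chain) and an (R)‑β‑silyloxy aldehyde (ring B + C2–C4), then oxidation.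
3. Ring A/side chain union: the C6–C1″ bond, by directed ortho‑metalation and Cu‑mediated SN2 allylation with an (E)‑allylic bromide.
4. Side chain: the (E)‑trisubstituted alkene from Zr‑catalysed methylalumination of a terminal alkyne; the tertiary carbinol from an ester and MeMgBr.
5. C2 stereocentre from Brown allylation of the ring‑B aldehyde; the third ring‑A oxygen from Ir‑catalysed C–H borylation/oxidation; the cyclising oxygen is differentiated as TIPS, then THP.

## Side‑chain fragment

**Step 1**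
Reactants: 1 hex‑5‑ynoic acid
Product: 2 methyl hex‑5‑ynoate
Conditions: MeOH, cat. H2SO4, reflux
Reagents that add atoms: methanol, CO
Why: Fischer esterification activates the carboxyl carbon for double Grignard addition.

**Step 2**
Reactants: 2 methyl hex‑5‑ynoate
Product: 3 2‑methylhept‑6‑yn‑2‑ol
Conditions: MeMgBr (3.3 equiv), THF, 0 °C → rt
Reagents that add atoms: methylmagnesium bromide, C[Mg]Br
Why: Double Grignard addition to the ester gives the tertiary carbinol; the extra equivalent covers deprotonation of the alkyne C–H.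

**Step 3**
Reactants: 3 2‑methylhept‑6‑yn‑2‑ol
Product: 4 triethyl[(2‑methylhept‑6‑yn‑2‑yl)oxy]silane
Conditions: TESOTf, 2,6‑lutidine, CH2Cl2, −78 → 0 °C
Reagents that add atoms: triethylsilyl triflate, CC[Si](CC)(CC)OS(=O)(=O)C(F)(F)F
Why: Silyl triflate silylation protects the hindered tertiary alcohol for the organometallic steps that follow.

**Step 4**
Reactants: 4 triethyl[(2‑methylhept‑6‑yn‑2‑yl)oxy]silane
Product: 5 (2E)‑3,7‑dimethyl‑7‑(triethylsilyloxy)oct‑2‑en‑1‑ol
Conditions: Me3Al, Cp2ZrCl2 (cat.), CH2Cl2, rt; then n‑BuLi, (CH2O)n, THF, −78 °C → rt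
Reagents that add atoms: trimethylaluminium, C[Al](C)C; paraformaldehyde, C=O
Why: Negishi Zr‑catalysed carboalumination adds Me and Al syn across the alkyne, and the alanate is hydroxymethylated with retention, fixing the (E)‑alkene.

**Step 5**
Reactants: 5 (2E)‑3,7‑dimethyl‑7‑(triethylsilyloxy)oct‑2‑en‑1‑ol
Product: 6 (2E)‑1‑bromo‑3,7‑dimethyl‑7‑(triethylsilyloxy)oct‑2‑ene
Conditions: MsCl, Et3N, THF, −45 °C; then LiBr, 0 °C (used crude)
Reagents that add atoms: lithium bromide, [Li+].[Br-]
Why: Mesylation and SN2 bromide displacement give the primary allylic bromide without allylic transposition or E/Z loss.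

## Ring‑A fragment

**Step 6**
Reactants: 7 resorcinol
Product: 8 1,3‑bis(methoxymethoxy)benzene
Conditions: NaH, MOMCl, DMF, 0 °C → rt
Reagents that add atoms: chloromethyl methyl ether, COCCl
Why: Williamson etherification installs MOM groups that protect the phenols and later act as ortho‑directing groups.

**Step 7**
Reactants: 8 1,3‑bis(methoxymethoxy)benzene
Product: 9 3,5‑bis(methoxymethoxy)phenol
Conditions: [Ir(OMe)(cod)]2 (1.5 mol %), dtbpy, B2pin2, THF, 80 °C; then aq. NaOH, H2O2, 0 °C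
Reagents that add atoms: hydrogen peroxide, OO (B2pin2 is transient; no boron remains)
Why: Sterically controlled Ir‑catalysed C–H borylation of a 1,3‑disubstituted arene occurs only at C5, and oxidation of the boronate gives the third oxygen as a free, differentiated phenol.

**Step 8**
Reactants: 9 3,5‑bis(methoxymethoxy)phenol
Product: 10 [3,5‑bis(methoxymethoxy)phenoxy]triisopropylsilane
Conditions: TIPSCl, imidazole, DMF, rt
Reagents that add atoms: triisopropylsilyl chloride, CC(C)[Si](Cl)(C(C)C)C(C)C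
Why: The bulky, non‑coordinating silyl ether blocks its two flanking positions, so the next lithiation goes only between the two OMOM groups.

## Union of ring A and side chain

**Step 9**
Reactants: 10 [3,5‑bis(methoxymethoxy)phenoxy]triisopropylsilane; 6 (2E)‑1‑bromo‑3,7‑dimethyl‑7‑(triethylsilyloxy)oct‑2‑ene
Product: 11 {4‑[(2E)‑3,7‑dimethyl‑7‑(triethylsilyloxy)oct‑2‑en‑1‑yl]‑3,5‑bis(methoxymethoxy)phenoxy}triisopropylsilane
Conditions: 10 (1.2 equiv), n‑BuLi, THF, 0 °C → rt; CuI, −40 °C; then 6, −78 → 0 °C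
Reagents that add atoms: none
Why: Directed ortho‑metalation at the doubly activated site, then SN2 (α) allylation of the arylcopper, places the chain between the two OMOM groups with the alkene geometry retained.

**Step 10**
Reactants: 11
Product: 12 4‑[(2E)‑3,7‑dimethyl‑7‑(triethylsilyloxy)oct‑2‑en‑1‑yl]‑3,5‑bis(methoxymethoxy)phenol
Conditions: TBAF (1.05 equiv), THF, 0 °C, 15 min
Reagents that add atoms: none
Why: Fluoride cleaves the aryl silyl ether (phenoxide leaving group) much faster than the hindered tertiary alkyl TES ether.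

**Step 11**
Reactants: 12
Product: 13 2‑{4‑[(2E)‑3,7‑dimethyl‑7‑(triethylsilyloxy)oct‑2‑en‑1‑yl]‑3,5‑bis(methoxymethoxy)phenoxy}tetrahydro‑2H‑pyran (racemic at the acetal carbon)
Conditions: 3,4‑dihydro‑2H‑pyran, PPTS (10 mol %), CH2Cl2, 0 °C → rt
Reagents that add atoms: 3,4‑dihydro‑2H‑pyran, C1=COCCC1
Why: Acid‑catalysed acetalisation gives a THP ether that directs ortho‑lithiation and later hydrolyses about 10^3 times faster than MOM, keeping the cyclising oxygen distinct.

## Ring‑B fragment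

**Step 12**
Reactants: 14 catechol
Product: 15 4‑bromobenzene‑1,2‑diol
Conditions: NBS, HBF4·OEt2, MeCN, −30 °C → rt
Reagents that add atoms: N‑bromosuccinimide, O=C1CCC(=O)N1Br
Why: Electrophilic aromatic bromination under acid activation is para‑selective and stops at the monobromide.

**Step 13**
Reactants: 15 4‑bromobenzene‑1,2‑diol
Product: 16 4‑bromo‑1,2‑bis(tert‑butyldimethylsilyloxy)benzene
Conditions: TBSCl, imidazole, DMF, rt
Reagents that add atoms: tert‑butyldimethylsilyl chloride, CC(C)(C)[Si](C)(C)Cl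
Why: Silyl ethers survive the organolithium steps, donate less than alkyl ethers (which limits benzylic ionisation later), and come off with fluoride at the end.

**Step 14**
Reactants: 16
Product: 17 3,4‑bis(tert‑butyldimethylsilyloxy)benzaldehyde
Conditions: n‑BuLi, THF, −78 °C; DMF, −78 °C → rt
Reagents that add atoms: N,N‑dimethylformamide, CN(C)C=O
Why: Br–Li exchange and formylation with DMF; the lithium is not ortho to a silyloxy group, so no retro‑Brook shift occurs.

**Step 15**
Reactants: 17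
Product: 18 (1R)‑1‑[3,4‑bis(tert‑butyldimethylsilyloxy)phenyl]but‑3‑en‑1‑ol
Conditions: lIpc2B(allyl) [from (+)‑Ipc2BOMe of the (−)‑α‑pinene series and allylMgBr], Et2O, −78 °C; ethanolamine work‑up
Reagents that add atoms: allylmagnesium bromide, C=CC[Mg]Br (allyl delivered via the chiral borane)
Why: Brown asymmetric allylboration through a chair Zimmerman–Traxler transition state; the (−)‑α‑pinene‑derived reagent attacks the Re face of the aryl aldehyde to give the (R)‑carbinol (typically >90 % ee), and the non‑basic work‑up spares the aryl TBS ethers.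

**Step 16**
Reactants: 18
Product: 19 {[(1R)‑1‑[3,4‑bis(tert‑butyldimethylsilyloxy)phenyl]but‑3‑en‑1‑yl]oxy}triethylsilane
Conditions: TESCl, imidazole, DMF, 0 °C → rt
Reagents that add atoms: triethylsilyl chloride, CC[Si](Cl)(CC)CC
Why: Silylation masks the carbinol as an acid‑labile TES ether that can later be removed without touching the aryl TBS groups.

**Step 17**
Reactants: 19
Product: 20 (3R)‑3‑[3,4‑bis(tert‑butyldimethylsilyloxy)phenyl]‑3‑(triethylsilyloxy)propanal
Conditions: OsO4 (2 mol %), NaIO4, 2,6‑lutidine, dioxane/H2O, rt (used promptly)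
Reagents that add atoms: osmium tetroxide, O=[Os](=O)(=O)=O; sodium periodate, [Na+].[O-]I(=O)(=O)=O
Why: Lemieux–Johnson cleavage of the only alkene gives the β‑silyloxy aldehyde without exposing the electron‑rich arene to ozone; the stereocentre is not involved.

## Key coupling and endgame

**Step 18**
Reactants: 13 (THP ether of the ring‑A/side‑chain fragment); 20 (3R)‑3‑[3,4‑bis(tert‑butyldimethylsilyloxy)phenyl]‑3‑(triethylsilyloxy)propanal
Product: 21 (3R)‑3‑[3,4‑bis(tert‑butyldimethylsilyloxy)phenyl]‑1‑{3‑[(2E)‑3,7‑dimethyl‑7‑(triethylsilyloxy)oct‑2‑en‑1‑yl]‑2,4‑bis(methoxymethoxy)‑6‑(tetrahydropyran‑2‑yloxy)phenyl}‑3‑(triethylsilyloxy)propan‑1‑ol (mixture at C1 and at the THP carbon)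
Conditions: 13 (1.3 equiv), n‑BuLi, TMEDA, THF, 0 °C, 1 h; then 20, −78 °C
Reagents that add atoms: none
Why: Directed ortho‑metalation at the only site type left (flanked by OTHP and OMOM), then 1,2‑addition to the aldehyde, forms C4–C4a with fixed regiochemistry; the new carbinol centre is removed in the next step.

**Step 19**
Reactants: 21
Product: 22 (3R)‑3‑[3,4‑bis(tert‑butyldimethylsilyloxy)phenyl]‑1‑{3‑[(2E)‑3,7‑dimethyl‑7‑(triethylsilyloxy)oct‑2‑en‑1‑yl]‑2,4‑bis(methoxymethoxy)‑6‑(tetrahydropyran‑2‑yloxy)phenyl}‑3‑(triethylsilyloxy)propan‑1‑one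
Conditions: Dess–Martin periodinane, NaHCO3, CH2Cl2, 0 °C → rt
Reagents that add atoms: none
Why: Buffered Dess–Martin oxidation gives the aryl ketone without affecting acetals, silyl ethers, the alkene or the β‑stereocentre.

**Step 20**
Reactants: 22
Product: 23 (3R)‑3‑[3,4‑bis(tert‑butyldimethylsilyloxy)phenyl]‑3‑hydroxy‑1‑{6‑hydroxy‑2,4‑bis(methoxymethoxy)‑3‑[(2E)‑3,7‑dimethyl‑7‑(triethylsilyloxy)oct‑2‑en‑1‑yl]phenyl}propan‑1‑one
Conditions: AcOH/THF/H2O (3:1:1), rt → 35 °C
Reagents that add atoms: none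
Why: Mild aqueous acetolysis removes only the THP acetal and the secondary TES ether, leaving MOM and aryl TBS intact, so one phenol and the carbinol are freed (loss of the tertiary TES here would not matter).

**Step 21**
Reactants: 23
Product: 24 (2S)‑2‑[3,4‑bis(tert‑butyldimethylsilyloxy)phenyl]‑6‑[(2E)‑3,7‑dimethyl‑7‑(triethylsilyloxy)oct‑2‑en‑1‑yl]‑5,7‑bis(methoxymethoxy)chroman‑4‑one
Conditions: PPh3, DIAD, toluene/THF, 0 °C
Reagents that add atoms: none
Why: Intramolecular Mitsunobu etherification, in which the only free phenol displaces the activated (R)‑carbinol by SN2 with inversion, sets (2S) and can only give the 6‑substituted flavanone.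

**Step 22**
Reactants: 24
Product: 25 (2S)‑2‑[3,4‑bis(tert‑butyldimethylsilyloxy)phenyl]‑5,7‑dihydroxy‑6‑[(2E)‑3,7‑dimethyl‑7‑(triethylsilyloxy)oct‑2‑en‑1‑yl]chroman‑4‑one
Conditions: TMSOTf, 2,2′‑bipyridyl, MeCN, 0 °C → rt; then H2O
Reagents that add atoms: none
Why: Bipyridyl‑buffered silyl triflate converts aryl MOM ethers to aryl TMS ethers that hydrolyse on work‑up, avoiding the Brønsted acid that would ionise the tertiary carbinol or cyclise the phenol onto the alkene.

**Step 23**
Reactants: 25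
Product: 26 prokinawan
Conditions: TBAF/AcOH (1:1), THF, 0 °C → rt
Reagents that add atoms: none
Why: Buffered fluoride removes the two aryl TBS ethers and the tertiary TES ether without generating the phenoxide that would racemise C2 by retro‑oxa‑Michael ring opening.

## Compound list

1 | hex‑5‑ynoic acid | C#CCCCC(=O)O | starting material
2 | methyl hex‑5‑ynoate | C#CCCCC(=O)OC | intermediate
3 | 2‑methylhept‑6‑yn‑2‑ol | C#CCCCC(C)(C)O | intermediate
4 | triethyl[(2‑methylhept‑6‑yn‑2‑yl)oxy]silane | C#CCCCC(C)(C)O[Si](CC)(CC)CC | intermediate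
5 | (2E)‑3,7‑dimethyl‑7‑(triethylsilyloxy)oct‑2‑en‑1‑ol | OC/C=C(\C)CCCC(C)(C)O[Si](CC)(CC)CC | intermediate
6 | (2E)‑1‑bromo‑3,7‑dimethyl‑7‑(triethylsilyloxy)oct‑2‑ene | BrC/C=C(\C)CCCC(C)(C)O[Si](CC)(CC)CC | intermediate
7 | resorcinol | Oc1cccc(O)c1 | starting material
8 | 1,3‑bis(methoxymethoxy)benzene | COCOc1cccc(OCOC)c1 | intermediate
9 | 3,5‑bis(methoxymethoxy)phenol | COCOc1cc(O)cc(OCOC)c1 | intermediate
10 | [3,5‑bis(methoxymethoxy)phenoxy]triisopropylsilane | COCOc1cc(O[Si](C(C)C)(C(C)C)C(C)C)cc(OCOC)c1 | intermediate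
11 | TIPS ether of 4‑[(2E)‑3,7‑dimethyl‑7‑(triethylsilyloxy)oct‑2‑enyl]‑3,5‑bis(methoxymethoxy)phenol | COCOc1cc(O[Si](C(C)C)(C(C)C)C(C)C)cc(OCOC)c1C/C=C(\C)CCCC(C)(C)O[Si](CC)(CC)CC | intermediate
12 | 4‑[(2E)‑3,7‑dimethyl‑7‑(triethylsilyloxy)oct‑2‑enyl]‑3,5‑bis(methoxymethoxy)phenol | COCOc1cc(O)cc(OCOC)c1C/C=C(\C)CCCC(C)(C)O[Si](CC)(CC)CC | intermediate
13 | THP ether of 12 (racemic acetal carbon) | COCOc1cc(OC2CCCCO2)cc(OCOC)c1C/C=C(\C)CCCC(C)(C)O[Si](CC)(CC)CC | intermediate
14 | catechol | Oc1ccccc1O | starting material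
15 | 4‑bromobenzene‑1,2‑diol | Oc1ccc(Br)cc1O | intermediate
16 | 4‑bromo‑1,2‑bis(tert‑butyldimethylsilyloxy)benzene | CC(C)(C)[Si](C)(C)Oc1ccc(Br)cc1O[Si](C)(C)C(C)(C)C | intermediate
17 | 3,4‑bis(tert‑butyldimethylsilyloxy)benzaldehyde | O=Cc1ccc(O[Si](C)(C)C(C)(C)C)c(O[Si](C)(C)C(C)(C)C)c1 | intermediate
18 | (1R)‑1‑[3,4‑bis(TBSO)phenyl]but‑3‑en‑1‑ol | C=CC[C@@H](O)c1ccc(O[Si](C)(C)C(C)(C)C)c(O[Si](C)(C)C(C)(C)C)c1 | intermediate
19 | TES ether of 18 (R) | C=CC[C@@H](O[Si](CC)(CC)CC)c1ccc(O[Si](C)(C)C(C)(C)C)c(O[Si](C)(C)C(C)(C)C)c1 | intermediate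
20 | (3R)‑3‑[3,4‑bis(TBSO)phenyl]‑3‑(triethylsilyloxy)propanal | O=CC[C@@H](O[Si](CC)(CC)CC)c1ccc(O[Si](C)(C)C(C)(C)C)c(O[Si](C)(C)C(C)(C)C)c1 | intermediate
21 | coupled secondary alcohol (3R; C1 and THP epimers) | COCOc1cc(OC2CCCCO2)c(C(O)C[C@@H](O[Si](CC)(CC)CC)c2ccc(O[Si](C)(C)C(C)(C)C)c(O[Si](C)(C)C(C)(C)C)c2)c(OCOC)c1C/C=C(\C)CCCC(C)(C)O[Si](CC)(CC)CC | intermediate
22 | aryl ketone (3R) | COCOc1cc(OC2CCCCO2)c(C(=O)C[C@@H](O[Si](CC)(CC)CC)c2ccc(O[Si](C)(C)C(C)(C)C)c(O[Si](C)(C)C(C)(C)C)c2)c(OCOC)c1C/C=C(\C)CCCC(C)(C)O[Si](CC)(CC)CC | intermediate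
23 | (3R)‑β‑hydroxy ketone with free 6′‑phenol | COCOc1cc(O)c(C(=O)C[C@@H](O)c2ccc(O[Si](C)(C)C(C)(C)C)c(O[Si](C)(C)C(C)(C)C)c2)c(OCOC)c1C/C=C(\C)CCCC(C)(C)O[Si](CC)(CC)CC | intermediate
24 | (2S)‑5,7‑bis(MOM)‑3′,4′‑bis(TBS)‑7″‑TES‑protected prokinawan | C/C(=C\Cc1c(OCOC)cc2c(c1OCOC)C(=O)C[C@@H](c1ccc(O[Si](C)(C)C(C)(C)C)c(O[Si](C)(C)C(C)(C)C)c1)O2)CCCC(C)(C)O[Si](CC)(CC)CC | intermediate
25 | (2S)‑3′,4′‑bis(TBS)‑7″‑TES‑protected prokinawan | C/C(=C\Cc1c(O)cc2c(c1O)C(=O)C[C@@H](c1ccc(O[Si](C)(C)C(C)(C)C)c(O[Si](C)(C)C(C)(C)C)c1)O2)CCCC(C)(C)O[Si](CC)(CC)CC | intermediate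
26 | prokinawan, (2S)‑2‑(3,4‑dihydroxyphenyl)‑5,7‑dihydroxy‑6‑[(2E)‑7‑hydroxy‑3,7‑dimethyloct‑2‑en‑1‑yl]chroman‑4‑one | C/C(=C\Cc1c(O)cc2c(c1O)C(=O)C[C@@H](c1ccc(O)c(O)c1)O2)CCCC(C)(C)O | target

## Summary

**Total step count:** 23.

**Longest linear sequence:** 14 steps (1–5, 9–11, 18–23). The ring‑A and ring‑B branches are each 12 steps to the target.

**Steps most likely to fail:**

1. **Step 18** (hindered di‑ortho‑alkoxy aryllithium with an enolisable β‑silyloxy aldehyde; enolisation or β‑elimination may compete). Fallback: reverse the polarity of the union. Trap lithiated 13 with N‑methoxy‑N‑methylacetamide to give the methyl ketone, then form C2–C3 by an enantioselective boron or Mukaiyama aldol with aldehyde 17, which gives the 22/23‑type aldol directly.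
2. **Step 21** (Mitsunobu closure; the electron‑rich benzylic carbinol may partly ionise and erode ee, or eliminate to the chalcone). Fallback: drop the SN2 closure. Convert lithiated 13 to the 6‑substituted 5,7‑bis(MOM)chromone (acylation with a 3‑(dimethylamino)acryloyl Weinreb amide, then THP removal and cyclisation), and introduce ring B with C2 set by Rh(I)‑ or Pd(II)/PyOx‑catalysed asymmetric conjugate addition of the 3,4‑bis(TBSO)phenylboronic acid made from 16.
3. **Step 22** (MOM removal beside a tertiary carbinol and an ortho‑allyl phenol; risk of chroman or tetrahydropyran formation). Fallback: change the protecting‑group scheme. Use SEM instead of MOM on resorcinol from step 6 (the same type of ortho‑directing group), so that all protecting groups in the endgame are fluoride‑ or MgBr2‑labile and no acid‑type MOM cleavage is needed.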